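The earlier runs and the new flask stem from a simulated flask for an exercise; noise was put on by code.

My reckoning takes the partner to use up substrate one for one, so the first number for a flask is its reach, 1.50: partner charge over substrate charge, the number of times the partner can turn over the substrate charged.

| flask | substrate | partner | gas | remark | time |
|---|---|---|---|---|---|
| ash | 0.20 M | 0.42 M | 20 mM (held) | run made earlier |  |
| cedar | 0.20 M | 0.66 M | 20 mM (held) | run made earlier |  |
| birch | 0.10 M | 0.30 M | 20 mM (held) | run made earlier |  |
| flask | 0.20 M | 0.300 M | 20 mM (held) |  | 20 min |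

| run | time / min | intermediate / % | target / % |
|---|---|---|---|
| ash | 2.50 | 58.9 | 2.7 |
| ash | 4.00 | 70.3 | 4.0 |
| ash | 5.00 | 74.6 | 5.5 |
| ash | 8.00 | 79.0 | 12.1 |
| ash | 10.0 | 79.7 | 16.6 |
| ash | 15.0 | 72.9 | 25.5 |
| ash | 20.0 | 65.0 | 32.0 |
| cedar | 2.50 | 74.4 | 3.1 |
| cedar | 4.00 | 84.7 | 5.8 |
| cedar | 5.00 | 86.9 | 7.7 |
| cedar | 8.00 | 85.3 | 14.1 |
| cedar | 10.0 | 81.8 | 18.8 |
| cedar | 15.0 | 73.3 | 28.1 |
| cedar | 20.0 | 64.4 | 34.9 |
| birch | 2.50 | 49.8 | 2.3 |
| birch | 5.00 | 68.2 | 5.5 |
| birch | 8.00 | 76.2 | 11.3 |
| birch | 12.0 | 75.7 | 18.1 |
| birch | 20.0 | 65.5 | 33.1 |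

(scatter of a reading: 0.5 percentage points)

- time up to 20 min at which intermediate stands highest
- the amount of intermediate, in percent of the substrate charged, at that time

- the earlier runs were read with a standard deviation of 0.5 percentage points
- at the start none of the gas is in solution

In this flask the reach stands above one, so substrate can go while a third of the partner remains. How slowly does the last substrate go on that excess? My own reckoning takes the one-for-one rate law through the ash readings at 5.00 min and gives this flask a tail time of 9.70 min, the time for substrate to fall by the factor e with the excess of partner taken as constant. How fast does intermediate drain? The target gained in ash between 10.0 min and 15.0 min reads as a drain time of 42.9 min, the mean intermediate over the target gained per minute, longer than the tail. The time allowed is 2.06 tail times, so I expect a flat peak before the end.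

The forecast says 71 % at 11.5 min: “Formation equals loss near 11.5 min”.

The flask peaks at 72.0 % at 10.9 min and holds 65.4 % at 20.0 min.

    substrate + partner → intermediate (k = 0.0180 L mol⁻¹ s⁻¹)
    gas ⇌ second reagent, rate k2*(csat - [second reagent]) (kL = 0.0810 s⁻¹)
    second reagent + intermediate → target (k = 0.0210 L mol⁻¹ s⁻¹)

At 200 min this flask keeps 33.3 % of its partner, and its reach gives 33.3 %. A neighbour charged with 0.50 M of substrate has a reach of 0.600: the partner is its limiting reagent, and 40.0 % of its substrate lies beyond that reach. At 20.0 min that neighbour holds 0.536 % of its partner and 40.3 % of its substrate, with 39.6 % as intermediate and 20.0 % as target. Its intermediate reaches 47.9 % at best.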